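**Retrosynthetic overview**
1. The target is 2α,6α,19-trihydroxylabda-8,13-dien-15,16-olide. The butenolide is bought intact and joined last at C12–C13 by sp3–sp2 Negishi coupling of a C12 iodide with 4-bromofuran-2(5H)-one.
2. The strategy rests on ring B: a cyclohexene whose only alkene is the tetrasubstituted C8=C9, with quaternary C10 and C7H2 on either side and the C5-H/C6-OH pair across the ring. This is a complete Diels–Alder retron, with C1–C4 of ring A as the four-carbon tether and the 6α-oxygen marking where a boron activator sat.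
3. Key disconnection: C5–C10 and C6–C7 by intramolecular Diels–Alder reaction of an open-chain E-alkenyl dicyclohexylborane triene. Rings A and B close together, and C6–B is then oxidised to C6–OH with retention.
4. The triene comes from a dienyne, made by Suzuki coupling of isopropenyl-Bpin with a tetrasubstituted vinyl iodide. The iodide comes from alkoxide-directed, iron-catalysed syn-methylmagnesiation/iodination of a skipped diyne, itself from an epoxide and a butynyl acetylide.
5. The epoxy alkyne comes from (S)-5-(hydroxymethyl)butyrolactone: C2 is from the chiral pool, C4 from two enolate alkylations (PMBOCH2 first, CH3 second, anti to CH2OTr), and the lactone carbonyl becomes the C5≡C6 alkyne.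

Key step: step 14

Remark: locants C1–C20 are the labdane locants of the target (C17 = CH3 on C8, C18 = 4α-CH3, C19 = 4β-CH2O, C20 = 10β-CH3); LDA, 4-methoxybenzyl chloromethyl ether and dicyclohexylborane are taken as purchased, pre-formed reagents.

**Route**

Step 1
Reactants: 1 (S)-5-(hydroxymethyl)dihydrofuran-2(3H)-one
Product: 2 (S)-5-[(trityloxy)methyl]dihydrofuran-2(3H)-one
Conditions: TrCl (1.1 equiv), Et3N (1.5 equiv), DMAP (cat.), CH2Cl2, 0 °C to rt
Reagents that add atoms: trityl chloride, ClC(c1ccccc1)(c1ccccc1)c1ccccc1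
Why: Tritylation of the primary alcohol through the trityl cation places a very large group on the γ-substituent, which later shields one enolate face, and leaves the stereocentre (future C2) untouched.

Step 2
Reactants: 2 (S)-5-[(trityloxy)methyl]dihydrofuran-2(3H)-one
Product: 3 (3S,5S)-3-[(4-methoxybenzyloxy)methyl]-5-[(trityloxy)methyl]dihydrofuran-2(3H)-one (trans epimer expected as major; used as the epimer mixture)
Conditions: LDA (1.1 equiv), THF, –78 °C; PMBOCH2Cl (1.3 equiv), –78 to –40 °C
Reagents that add atoms: 4-methoxybenzyl chloromethyl ether, COc1ccc(COCCl)cc1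
Why: C-alkylation of the lithium lactone enolate with a reactive α-chloro ether should install the future C19 carbon, and the configuration of this centre is irrelevant because it is planarised again in step 3.

Step 3
Reactants: 3 (3S,5S)-3-[(4-methoxybenzyloxy)methyl]-5-[(trityloxy)methyl]dihydrofuran-2(3H)-one
Product: 4 (3R,5S)-3-[(4-methoxybenzyloxy)methyl]-3-methyl-5-[(trityloxy)methyl]dihydrofuran-2(3H)-one (α-quaternary lactone)
Conditions: LDA (1.2 equiv), THF, –78 °C; MeI (3 equiv), DMPU (2 equiv), –78 °C
Reagents that add atoms: iodomethane, CI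
Why: Enolate alkylation of the tetrasubstituted lactone enolate should occur on the face anti to the CH2OTr group, so that CH3 (C18) ends up trans and CH2OPMB (C19) cis to it, which sets C4; holding the enolate at –78 °C should suppress β-elimination of the PMB alkoxide.

Step 4
Reactants: 4 (3R,5S)-3-[(4-methoxybenzyloxy)methyl]-3-methyl-5-[(trityloxy)methyl]dihydrofuran-2(3H)-one
Product: 5 (3R,5S)-3-[(4-methoxybenzyloxy)methyl]-3-methyl-5-[(trityloxy)methyl]tetrahydrofuran-2-ol (lactol; anomer mixture)
Conditions: DIBAL-H (1.2 equiv), CH2Cl2, –78 °C; aq. Rochelle salt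
Reagents that add atoms: none
Why: Partial reduction with DIBAL-H should stop at the lactol because the aluminium hemiacetal is stable at –78 °C, and no stereocentre is involved.

Step 5
Reactants: 5 (3R,5S)-3-[(4-methoxybenzyloxy)methyl]-3-methyl-5-[(trityloxy)methyl]tetrahydrofuran-2-ol
Product: 6 (2S,4S)-4-[(4-methoxybenzyloxy)methyl]-4-methyl-1-(trityloxy)hex-5-yn-2-ol
Conditions: dimethyl (1-diazo-2-oxopropyl)phosphonate (2.5 equiv), K2CO3 (4 equiv), MeOH, rt to 45 °C
Reagents that add atoms: dimethyl (1-diazo-2-oxopropyl)phosphonate, CC(=O)C(=[N+]=[N-])P(=O)(OC)OC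
Why: Seyferth–Gilbert homologation in the Ohira–Bestmann version should trap the open hydroxy-aldehyde form of the lactol and turn the non-enolisable aldehyde carbon (C5) into the terminal alkyne C5≡C6, releasing the C2 hydroxyl without touching either stereocentre.

Step 6
Reactants: 6 (2S,4S)-4-[(4-methoxybenzyloxy)methyl]-4-methyl-1-(trityloxy)hex-5-yn-2-ol
Product: 8 (2S,4S)-4-[(4-methoxybenzyloxy)methyl]-4-methyl-6-(trimethylsilyl)hex-5-yne-1,2-diol, via bis-silyl trityl ether 7 (not isolated)
Conditions: n-BuLi (2.2 equiv), THF, –78 °C; TMSCl (2.5 equiv), –78 to 0 °C; then MeOH, TsOH·H2O (to pH 2), rt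
Reagents that add atoms: chlorotrimethylsilane, C[Si](C)(C)Cl
Why: The alkoxide/acetylide dianion is silylated on O and C, and acid-catalysed methanolysis then cleaves the labile O–SiMe3 bond and the trityl ether (via the trityl cation), while the alkynyl C–Si bond and the PMB ether are stable to catalytic TsOH at rt.

Step 7
Reactants: 8 (2S,4S)-4-[(4-methoxybenzyloxy)methyl]-4-methyl-6-(trimethylsilyl)hex-5-yne-1,2-diol
Product: 10 (S)-2-[(S)-2-[(4-methoxybenzyloxy)methyl]-2-methyl-4-(trimethylsilyl)but-3-yn-1-yl]oxirane (epoxy silyl-alkyne), via primary tosylate 9 (not isolated)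
Conditions: NaH (2.5 equiv), N-tosylimidazole (1.05 equiv), THF, 0 °C to rt
Reagents that add atoms: none
Why: The less hindered primary alkoxide should be sulfonylated selectively and the C2 alkoxide then closes the oxirane by intramolecular Williamson displacement (3-exo-tet) at C1, so the C2–O bond is never broken and C2 keeps its configuration; the aprotic base avoids protodesilylation of the alkyne.

Step 8
Reactants: 10 epoxy silyl-alkyne; 11 4-(tert-butyldimethylsilyloxy)but-1-yne
Product: 12 (6R,8S)-1-(tert-butyldimethylsilyloxy)-8-[(4-methoxybenzyloxy)methyl]-8-methyl-10-(trimethylsilyl)deca-3,9-diyn-6-ol (skipped diyne carbinol)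
Conditions: 11 (1.5 equiv), n-BuLi (1.45 equiv), THF, –78 °C; BF3·OEt2 (1.5 equiv); then 10, –78 °C
Reagents that add atoms: none
Why: Yamaguchi–Hirao alkynylation: the BF3-activated terminal epoxide should be opened by the lithium acetylide at the unhindered CH2 (C1), attaching C9–C12 and leaving the C2 stereocentre untouched.

Step 9
Reactants: 12 skipped diyne carbinol
Product: 13 (6R,8S)-1,6-bis(tert-butyldimethylsilyloxy)-8-[(4-methoxybenzyloxy)methyl]-8-methyl-10-(trimethylsilyl)deca-3,9-diyne
Conditions: TBSCl (1.5 equiv), imidazole (3 equiv), DMAP (cat.), DMF, rt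
Reagents that add atoms: tert-butyldimethylsilyl chloride, CC(C)(C)[Si](C)(C)Cl
Why: Silylation masks the C2 oxygen so that only the C12 oxygen can direct the carbometalation of step 11, and provides the bulky group that later prefers the equatorial position of the tether chair.

Step 10
Reactants: 13 bis-TBS ether
Product: 14 (6R,8S)-6-(tert-butyldimethylsilyloxy)-8-[(4-methoxybenzyloxy)methyl]-8-methyl-10-(trimethylsilyl)deca-3,9-diyn-1-ol
Conditions: CSA (0.1 equiv), MeOH/CH2Cl2 (1:1), 0 °C
Reagents that add atoms: none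
Why: Acid-catalysed methanolysis of silyl ethers depends strongly on steric hindrance, so the primary TBS ether should be cleaved well before the secondary one, and the alkynylsilane and PMB ether are inert to catalytic CSA at 0 °C.

Step 11
Reactants: 14 homopropargylic alcohol
Product: 16 (3E,6S,8S)-6-(tert-butyldimethylsilyloxy)-3-iodo-8-[(4-methoxybenzyloxy)methyl]-4,8-dimethyl-10-(trimethylsilyl)dec-3-en-9-yn-1-ol (tetrasubstituted vinyl iodide), via alkenylmagnesium alkoxide 15 (not isolated)
Conditions: Fe(acac)3 (0.2 equiv), MeMgBr (5 equiv), THF, –78 to 0 °C; then I2 (6 equiv) in THF, –78 to 0 °C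
Reagents that add atoms: methylmagnesium bromide, C[Mg]Br; iodine, II
Why: Iron-catalysed, alkoxide-directed carbomagnesiation of the homopropargylic alkoxide should add CH3 to the distal alkyne carbon (C10) and magnesium to the proximal one (C9) in syn fashion through a five-membered oxamagnesacycle, and iodinolysis of the C–Mg bond with retention then gives the E iodide with iodine cis to C20 and C11 cis to C1; the hindered silyl alkyne has no directing alkoxide and should not react.

Step 12
Reactants: 16 tetrasubstituted vinyl iodide; 17 isopropenylboronic acid pinacol ester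
Product: 18 (3E,6R,8S)-6-(tert-butyldimethylsilyloxy)-8-[(4-methoxybenzyloxy)methyl]-4,8-dimethyl-3-(prop-1-en-2-yl)-10-(trimethylsilyl)dec-3-en-9-yn-1-ol
Conditions: 17 (2 equiv), Pd(dppf)Cl2·CH2Cl2 (10 mol%), Cs2CO3 (3 equiv), THF/H2O (10:1), 60 °C
Reagents that add atoms: none
Why: Suzuki–Miyaura coupling proceeds with retention at the sp2 carbon in every elementary step, so iodine should be replaced by the isopropenyl group to give the C7=C8–C9=C10 diene with the C9=C10 geometry unchanged.

Step 13
Reactants: 18 silyl dienyne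
Product: 19 (3E,6R,8S)-6-(tert-butyldimethylsilyloxy)-8-[(4-methoxybenzyloxy)methyl]-4,8-dimethyl-3-(prop-1-en-2-yl)dec-3-en-9-yn-1-ol (acyclic dienyne)
Conditions: K2CO3 (1.5 equiv), MeOH, rt
Reagents that add atoms: none
Why: Base-catalysed methanolysis cleaves only the alkynyl C–Si bond (TBS ether, PMB ether and diene are inert), so the terminal alkyne is unveiled just before it is needed.

Step 14
Reactants: 19 acyclic dienyne
Product: 22 2α-(tert-butyldimethylsilyloxy)-19-(4-methoxybenzyloxy)-13,14,15,16-tetranorlabd-8-ene-6α,12-diol, via E-alkenylborane triene 20 (not isolated), via 6α-boryl trans-decalin 21 (not isolated)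
Conditions: Cy2BH (2.3 equiv), THF, 0 °C to rt; then toluene, 80 °C (sealed, Ar); then 3 M NaOH, 30% H2O2, 0 °C to rt
Reagents that add atoms: hydrogen peroxide, OO
Why: Syn, anti-Markovnikov hydroboration of the only terminal alkyne (the second equivalent of Cy2BH is spent on C12-OH as the borinate) should give the E-alkenylborane 20, whose vacant boron p orbital lowers the LUMO of C5=C6, and on heating this dienophile should add to the C7=C8–C9=C10 diene in a concerted, asynchronous intramolecular Diels–Alder reaction that forms C5–C10 and C6–C7. The closest known reaction types are Diels–Alder reactions of alkenyl dialkylboranes generated by alkyne hydroboration and oxidised afterwards, and thermal cyclisations of 1,7,9-decatrienes, so the step joins two known reaction types and extends them to a diene terminus that is fully substituted. Ring B closes as the six-membered cycloadduct ring with its alkene left at C8=C9, and ring A closes at the same time as a six-membered carbocycle in the fused mode through a chair-like C1–C4 tether. C10 (10β-CH3) is set by the C9=C10 geometry (tether outside, C20 inside), C5 (5α-H, trans fusion) by the tether-exo/boron-endo transition state, and C6 by the E geometry of the alkenylborane, which places boron trans to C4 and hence 6α; alkaline H2O2 then replaces boron by hydroxyl with retention through 1,2-migration of C6 from boron to oxygen. The step needs the boron-endo, trans-fused transition state on the diene face that keeps C2-OTBS equatorial, and this is secured by the fixed geometries of both π-components and by the chair of the tether, since addition to the other face would stack C2-OTBS, C18 and C20 in 1,3-diaxial positions, while geminal substitution at C4 favours the folded tether. The [1,5]-hydrogen shift from C20 to C7 is reversible and returns the same C9=C10 geometry, so it should not divert material, and the real uncertainty is the steric cost of joining neopentyl C5 to fully substituted C10.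

Step 15
Reactants: 22 decalin 6α,12-diol
Product: 23 2α-(tert-butyldimethylsilyloxy)-12-iodo-19-(4-methoxybenzyloxy)-13,14,15,16-tetranorlabd-8-en-6α-ol (C12 iodide)
Conditions: I2 (1.2 equiv), PPh3 (1.2 equiv), imidazole (2.5 equiv), CH2Cl2, 0 °C
Reagents that add atoms: iodine, II
Why: Appel iodination (alkoxyphosphonium salt, then SN2 by iodide) should be selective for the unhindered primary C12 alcohol, because the secondary 6α-hydroxyl next to C5 and the quaternary C4 reacts far more slowly.

Step 16
Reactants: 23 C12 iodide; 24 4-bromofuran-2(5H)-one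
Product: 27 2α-(tert-butyldimethylsilyloxy)-6α-hydroxy-19-(4-methoxybenzyloxy)labda-8,13-dien-15,16-olide (protected target), via dilithio species 25 (not isolated), via alkylzinc chloride 26 (not isolated)
Conditions: t-BuLi (3.1 equiv), Et2O, –78 °C; ZnCl2 (2.2 equiv, THF), –78 to 0 °C; then 24 (1.5 equiv), Pd(dppf)Cl2·CH2Cl2 (5 mol%), THF, rt
Reagents that add atoms: none
Why: After deprotonation of the C6 hydroxyl by the first equivalent of t-BuLi, iodine–lithium exchange and transmetalation to zinc should give a primary alkylzinc reagent that undergoes Negishi coupling with the vinylogous acyl bromide 24, forming C12–C13 and attaching the intact butenolide.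

Step 17
Reactants: 27 protected target
Product: 28 2α-(tert-butyldimethylsilyloxy)-6α,19-dihydroxylabda-8,13-dien-15,16-olide
Conditions: DDQ (1.3 equiv), CH2Cl2/pH 7 buffer (10:1), 0 °C to rt
Reagents that add atoms: none
Why: DDQ oxidises the electron-rich 4-methoxybenzyl ether to an oxocarbenium ion that water hydrolyses to the C19 alcohol and anisaldehyde, and the isolated tetrasubstituted alkene, the butenolide and the TBS ether should not react.

Step 18
Reactants: 28 2α-silyl ether
Product: 29 2α,6α,19-trihydroxylabda-8,13-dien-15,16-olide (target CNP0387838.1; 2R,4S,5R,6S,10S at the labdane locants)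
Conditions: HF·pyridine, THF/pyridine, 0 °C to rt
Reagents that add atoms: none
Why: Fluoride cleavage of the Si–O bond under mildly acidic conditions should free the 2α-hydroxyl without exposing the base-sensitive butenolide to basic fluoride, giving the target.

**Compound list**
1 | (S)-5-(hydroxymethyl)dihydrofuran-2(3H)-one | OC[C@@H]1CCC(=O)O1 | starting material
2 | (S)-5-[(trityloxy)methyl]dihydrofuran-2(3H)-one | c1ccccc1C(c1ccccc1)(c1ccccc1)OC[C@@H]1CCC(=O)O1 | intermediate
3 | (3S,5S)-3-[(4-methoxybenzyloxy)methyl]-5-[(trityloxy)methyl]dihydrofuran-2(3H)-one (trans epimer drawn) | c1ccccc1C(c1ccccc1)(c1ccccc1)OC[C@@H]1C[C@@H](COCc2ccc(OC)cc2)C(=O)O1 | intermediate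
4 | (3R,5S)-3-[(4-methoxybenzyloxy)methyl]-3-methyl-5-[(trityloxy)methyl]dihydrofuran-2(3H)-one | c1ccccc1C(c1ccccc1)(c1ccccc1)OC[C@@H]1C[C@](C)(COCc2ccc(OC)cc2)C(=O)O1 | intermediate
5 | (3R,5S)-3-[(4-methoxybenzyloxy)methyl]-3-methyl-5-[(trityloxy)methyl]tetrahydrofuran-2-ol (anomer mixture) | c1ccccc1C(c1ccccc1)(c1ccccc1)OC[C@@H]1C[C@](C)(COCc2ccc(OC)cc2)C(O)O1 | intermediate
6 | (2S,4S)-4-[(4-methoxybenzyloxy)methyl]-4-methyl-1-(trityloxy)hex-5-yn-2-ol | c1ccccc1C(c1ccccc1)(c1ccccc1)OC[C@@H](O)C[C@](C)(COCc1ccc(OC)cc1)C#C | intermediate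
7 | O,C-bis(trimethylsilyl) derivative of 6 (2-OTMS, 6-TMS) | c1ccccc1C(c1ccccc1)(c1ccccc1)OC[C@@H](O[Si](C)(C)C)C[C@](C)(COCc1ccc(OC)cc1)C#C[Si](C)(C)C | intermediate (not isolated)
8 | (2S,4S)-4-[(4-methoxybenzyloxy)methyl]-4-methyl-6-(trimethylsilyl)hex-5-yne-1,2-diol | OC[C@@H](O)C[C@](C)(COCc1ccc(OC)cc1)C#C[Si](C)(C)C | intermediate
9 | primary 1-O-tosylate of 8 | Cc1ccc(cc1)S(=O)(=O)OC[C@@H](O)C[C@](C)(COCc1ccc(OC)cc1)C#C[Si](C)(C)C | intermediate (not isolated)
10 | (S)-2-[(S)-2-[(4-methoxybenzyloxy)methyl]-2-methyl-4-(trimethylsilyl)but-3-yn-1-yl]oxirane | C1O[C@H]1C[C@](C)(COCc1ccc(OC)cc1)C#C[Si](C)(C)C | intermediate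
11 | 4-(tert-butyldimethylsilyloxy)but-1-yne | C#CCCO[Si](C)(C)C(C)(C)C | starting material
12 | (6R,8S)-1-(tert-butyldimethylsilyloxy)-8-[(4-methoxybenzyloxy)methyl]-8-methyl-10-(trimethylsilyl)deca-3,9-diyn-6-ol | CC(C)(C)[Si](C)(C)OCCC#CC[C@@H](O)C[C@](C)(COCc1ccc(OC)cc1)C#C[Si](C)(C)C | intermediate
13 | (6R,8S)-1,6-bis(tert-butyldimethylsilyloxy)-8-[(4-methoxybenzyloxy)methyl]-8-methyl-10-(trimethylsilyl)deca-3,9-diyne | CC(C)(C)[Si](C)(C)OCCC#CC[C@@H](O[Si](C)(C)C(C)(C)C)C[C@](C)(COCc1ccc(OC)cc1)C#C[Si](C)(C)C | intermediate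
14 | (6R,8S)-6-(tert-butyldimethylsilyloxy)-8-[(4-methoxybenzyloxy)methyl]-8-methyl-10-(trimethylsilyl)deca-3,9-diyn-1-ol | OCCC#CC[C@@H](O[Si](C)(C)C(C)(C)C)C[C@](C)(COCc1ccc(OC)cc1)C#C[Si](C)(C)C | intermediate
15 | C9-alkenylmagnesium bromide / C12 bromomagnesium alkoxide from syn-methylmagnesiation of 14 (Mg cis to C20) | Br[Mg]OCC/C([Mg]Br)=C(/C)C[C@@H](O[Si](C)(C)C(C)(C)C)C[C@](C)(COCc1ccc(OC)cc1)C#C[Si](C)(C)C | intermediate (not isolated)
16 | (3E,6S,8S)-6-(tert-butyldimethylsilyloxy)-3-iodo-8-[(4-methoxybenzyloxy)methyl]-4,8-dimethyl-10-(trimethylsilyl)dec-3-en-9-yn-1-ol | OCC/C(I)=C(/C)C[C@@H](O[Si](C)(C)C(C)(C)C)C[C@](C)(COCc1ccc(OC)cc1)C#C[Si](C)(C)C | intermediate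
17 | isopropenylboronic acid pinacol ester | CC(=C)B1OC(C)(C)C(C)(C)O1 | starting material
18 | (3E,6R,8S)-6-(tert-butyldimethylsilyloxy)-8-[(4-methoxybenzyloxy)methyl]-4,8-dimethyl-3-(prop-1-en-2-yl)-10-(trimethylsilyl)dec-3-en-9-yn-1-ol | OCC/C(C(C)=C)=C(/C)C[C@@H](O[Si](C)(C)C(C)(C)C)C[C@](C)(COCc1ccc(OC)cc1)C#C[Si](C)(C)C | intermediate
19 | (3E,6R,8S)-6-(tert-butyldimethylsilyloxy)-8-[(4-methoxybenzyloxy)methyl]-4,8-dimethyl-3-(prop-1-en-2-yl)dec-3-en-9-yn-1-ol | OCC/C(C(C)=C)=C(/C)C[C@@H](O[Si](C)(C)C(C)(C)C)C[C@](C)(COCc1ccc(OC)cc1)C#C | intermediate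
20 | O12-dicyclohexylboryl, C6-(E)-dicyclohexylboryl triene (C5=C6 E, C9=C10 with C20 inside) | C1CCCCC1B(C1CCCCC1)OCC/C(C(C)=C)=C(/C)C[C@@H](O[Si](C)(C)C(C)(C)C)C[C@](C)(COCc1ccc(OC)cc1)/C=C/B(C1CCCCC1)C1CCCCC1 | intermediate (not isolated)
21 | 6α-dicyclohexylboryl trans-decalin with 12-O-dicyclohexylborinate (2α-OTBS, 19-OPMB, 5α-H, 10β-CH3, Δ8) | CC1=C(CCOB(C3CCCCC3)C3CCCCC3)[C@@]2(C)C[C@@H](O[Si](C)(C)C(C)(C)C)C[C@](C)(COCc3ccc(OC)cc3)[C@@H]2[C@@H](B(C3CCCCC3)C3CCCCC3)C1 | intermediate (not isolated)
22 | 2α-(tert-butyldimethylsilyloxy)-19-(4-methoxybenzyloxy)-13,14,15,16-tetranorlabd-8-ene-6α,12-diol | CC1=C(CCO)[C@@]2(C)C[C@@H](O[Si](C)(C)C(C)(C)C)C[C@](C)(COCc3ccc(OC)cc3)[C@@H]2[C@@H](O)C1 | intermediate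
23 | 2α-(tert-butyldimethylsilyloxy)-12-iodo-19-(4-methoxybenzyloxy)-13,14,15,16-tetranorlabd-8-en-6α-ol | CC1=C(CCI)[C@@]2(C)C[C@@H](O[Si](C)(C)C(C)(C)C)C[C@](C)(COCc3ccc(OC)cc3)[C@@H]2[C@@H](O)C1 | intermediate
24 | 4-bromofuran-2(5H)-one | BrC1=CC(=O)OC1 | starting material
25 | C12-lithio, O6-lithium alkoxide derived from 23 | CC1=C(CC[Li])[C@@]2(C)C[C@@H](O[Si](C)(C)C(C)(C)C)C[C@](C)(COCc3ccc(OC)cc3)[C@@H]2[C@@H](O[Li])C1 | intermediate (not isolated)
26 | C12-alkylzinc chloride (O6 as chlorozinc alkoxide) | CC1=C(CC[Zn]Cl)[C@@]2(C)C[C@@H](O[Si](C)(C)C(C)(C)C)C[C@](C)(COCc3ccc(OC)cc3)[C@@H]2[C@@H](O[Zn]Cl)C1 | intermediate (not isolated)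
27 | 2α-(tert-butyldimethylsilyloxy)-6α-hydroxy-19-(4-methoxybenzyloxy)labda-8,13-dien-15,16-olide | CC1=C(CCC3=CC(=O)OC3)[C@@]2(C)C[C@@H](O[Si](C)(C)C(C)(C)C)C[C@](C)(COCc3ccc(OC)cc3)[C@@H]2[C@@H](O)C1 | intermediate
28 | 2α-(tert-butyldimethylsilyloxy)-6α,19-dihydroxylabda-8,13-dien-15,16-olide | CC1=C(CCC3=CC(=O)OC3)[C@@]2(C)C[C@@H](O[Si](C)(C)C(C)(C)C)C[C@](C)(CO)[C@@H]2[C@@H](O)C1 | intermediate
29 | 2α,6α,19-trihydroxylabda-8,13-dien-15,16-olide (CNP0387838.1) | CC1=C(CCC2=CC(=O)OC2)[C@@]2(C)C[C@@H](O)C[C@](C)(CO)[C@@H]2[C@@H](O)C1 | target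

**Step count and risks**
Total step count: 18. Longest linear sequence: 18 steps (1 to 29); 11, 17 and 24 are bought and enter directly.

Steps most likely to fail, riskiest first:

1. Step 14. The cycloaddition may be too slow, because the reactive s-cis diene conformer is destabilised by the inside C20 methyl and the new bond joins neopentyl C5 to fully substituted C10. Prolonged heating would then allow dehydroboration or redistribution of the alkenylborane, or hydroboration of the diene, and a late, loose transition state could erode endo and facial selectivity. The fallback replaces boron activation by carbonyl activation followed by Baeyer–Villiger oxidation, and sets out from dienyne 19. Double deprotonation (n-BuLi, 2.1 equiv) and addition of acetaldehyde should give the propargylic diol F1. Red-Al trans-hydroalumination should give the (E)-allylic diol F2, and MnO2 should oxidise only the allylic alcohol to the (E)-enone F3. Me2AlCl-promoted intramolecular Diels–Alder reaction through the acyl-endo, tether-exo transition state, which has the same stereochemical consequences as the boron-endo one, should give the 6α-acetyl trans-decalin F4. Baeyer–Villiger oxidation with bis(trimethylsilyl) peroxide and a catalytic Lewis acid, which spares isolated alkenes, should give the 6α-acetate F5 by migration of C6 with retention. Methanolysis (K2CO3, MeOH) returns to the route at diol 22.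

2. Step 5. The 3,3-disubstituted lactol may stay almost entirely ring-closed, and its neopentyl aldehyde form may be intercepted by the diazophosphonate anion more slowly than the reagent decomposes, so conversion stalls. The fallback works on an open-chain aldehyde instead of the lactol and sets out from lactone 4. LiAlH4 should give the diol F6, and TESCl/imidazole the bis-TES ether F7. Swern conditions oxidise a primary TES ether directly and in preference to a secondary one, which should give the aldehyde F8. Ohira–Bestmann homologation of this free aldehyde should give the alkyne F9; if the secondary TES group is lost under K2CO3/MeOH the product is 6 itself. n-BuLi/TMSCl then gives the C-silyl alkyne F10, and TsOH/MeOH removes TES and trityl to rejoin the route at diol 8.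

3. Step 16. Protonation of the alkyllithium or alkylzinc by adventitious or internal proton sources, addition of the metal alkoxide to the bromobutenolide, or β-hydride elimination from the alkylpalladium intermediate could divert the coupling. The fallback uses no organometallic reagent: nickel-catalysed reductive cross-electrophile coupling of iodide 23 with 24 (NiBr2·glyme, 4,4′-di-tert-butyl-2,2′-bipyridine, Zn dust, NaI, DMA, rt). An alkyl radical formed from the iodide is captured by the vinylnickel species, and free hydroxyl groups are tolerated. It sets out from 23 and returns directly at 27 without any new intermediate.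

**Further compounds**
F1 | step 14 | (8S,10R,13E)-propargylic diol: 19 with its alkyne terminus bearing CH(OH)CH3 (carbinol epimers) | OCC/C(C(C)=C)=C(/C)C[C@@H](O[Si](C)(C)C(C)(C)C)C[C@](C)(COCc1ccc(OC)cc1)C#CC(C)O
F2 | step 14 | (E)-allylic diol (C5=C6 E, C6 bearing CH(OH)CH3) | OCC/C(C(C)=C)=C(/C)C[C@@H](O[Si](C)(C)C(C)(C)C)C[C@](C)(COCc1ccc(OC)cc1)/C=C/C(C)O
F3 | step 14 | (E)-enone triene (C5=C6 E, C6 bearing acetyl; C12-OH free) | OCC/C(C(C)=C)=C(/C)C[C@@H](O[Si](C)(C)C(C)(C)C)C[C@](C)(COCc1ccc(OC)cc1)/C=C/C(C)=O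
F4 | step 14 | 6α-acetyl-2α-(tert-butyldimethylsilyloxy)-19-(4-methoxybenzyloxy)-13,14,15,16-tetranorlabd-8-en-12-ol | CC1=C(CCO)[C@@]2(C)C[C@@H](O[Si](C)(C)C(C)(C)C)C[C@](C)(COCc3ccc(OC)cc3)[C@@H]2[C@@H](C(C)=O)C1
F5 | step 14 | 6α-acetoxy-2α-(tert-butyldimethylsilyloxy)-19-(4-methoxybenzyloxy)-13,14,15,16-tetranorlabd-8-en-12-ol | CC1=C(CCO)[C@@]2(C)C[C@@H](O[Si](C)(C)C(C)(C)C)C[C@](C)(COCc3ccc(OC)cc3)[C@@H]2[C@@H](OC(C)=O)C1
F6 | step 5 | 2-[(4-methoxybenzyloxy)methyl]-2-methyl-5-(trityloxy)pentane-1,4-diol (stereocentres as in 4) | c1ccccc1C(c1ccccc1)(c1ccccc1)OC[C@@H](O)C[C@](C)(COCc1ccc(OC)cc1)CO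
F7 | step 5 | bis(triethylsilyl) ether of F6 | c1ccccc1C(c1ccccc1)(c1ccccc1)OC[C@@H](O[Si](CC)(CC)CC)C[C@](C)(COCc1ccc(OC)cc1)CO[Si](CC)(CC)CC
F8 | step 5 | 2-[(4-methoxybenzyloxy)methyl]-2-methyl-4-(triethylsilyloxy)-5-(trityloxy)pentanal | c1ccccc1C(c1ccccc1)(c1ccccc1)OC[C@@H](O[Si](CC)(CC)CC)C[C@](C)(COCc1ccc(OC)cc1)C=O
F9 | step 5 | 2-O-triethylsilyl ether of alkynol 6 | c1ccccc1C(c1ccccc1)(c1ccccc1)OC[C@@H](O[Si](CC)(CC)CC)C[C@](C)(COCc1ccc(OC)cc1)C#C
F10 | step 5 | 6-(trimethylsilyl) derivative of F9 | c1ccccc1C(c1ccccc1)(c1ccccc1)OC[C@@H](O[Si](CC)(CC)CC)C[C@](C)(COCc1ccc(OC)cc1)C#C[Si](C)(C)C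
F0 | step 16 | none | none
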